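**Minutes of the meeting on the flask.** The meeting began by setting two charges side by side: in this flask, where starting material in the first phase meets a reagent held in a second phase, the protic impurity is charged in far smaller amount than the starting material.

| setting | Tuesday's | Thursday's | flask |
|---|---|---|---|
| starting material | 0.25 M | 0.25 M | 0.25 M |
| reagent in the second phase | 1.5 equiv | 1.5 equiv | 1.50 equiv |
| protic impurity | 7 mM | 11 mM | 5.00 mM |
| remark | run made earlier | run made earlier |  |
| time |  |  | 3.0 d |
| volume of the second phase over the first |  |  | 1.0 |

| run | time / h | target / % | starting material / % |
|---|---|---|---|
| Tuesday's | 8.00 | 2 | 96 |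
| Tuesday's | 15.0 | 6 | 94 |
| Tuesday's | 25.0 | 10 | 86 |
| Tuesday's | 30.0 | 18 | 82 |
| Tuesday's | 40.0 | 25 | 73 |
| Thursday's | 4.00 | 0 | 96 |
| Thursday's | 10.0 | 1 | 92 |
| Thursday's | 20.0 | 9 | 87 |
| Thursday's | 30.0 | 15 | 77 |
| Thursday's | 40.0 | 21 | 69 |

(each reading ± 2 percentage points)

- in the second phase: reagent in the second phase; everything else is in the first
- charges count per volume of the first phase; a concentration in a rate is the amount of a species over the volume of its own phase; every rate counts per litre of the first phase
- the earlier runs hold the two phases in the same ratio of volumes as the flask asked about

1. target at 3.0 d, in percent of the starting material charged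
2. part of the starting material charged that has reacted at 3.0 d

The first speaker wrote the balance of that smaller charge. If each impurity takes one starting material and is then gone, as in a titration, the impurity is the limiting reagent of that side step, and the flask loses 2.00% of its charge that way. She named this the impurity share, the protic impurity charged over the starting material charged.

The second speaker defined the gap as the starting material reacted minus the target found, and held it against the share at 40.0 h. Tuesday's run shows a gap of 2 percentage points on a share of 2.80%, and Thursday's shows 10 points on a share of 4.40%. With 2 points on each reading, the meeting took this as a loose match. The minutes commit to this reckoning: the flask's gap will hold the share plus a remainder whose size these two gaps leave open.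

The forecast gave 43% target and 47% reacted, on the ground that the gap “roughly tracks the impurity charge”, so its two numbers stand 4 points apart.

**The flask.** At 3.0 d it gives 35.0% target and 42.7% reacted, a gap of 7.7 points, wider than the forecast's.

    reagent in the reaction phase ⇌ reagent in the second phase, rate k1*([reagent in the reaction phase] - [reagent in the second phase]/K1) per volume of the first phase (partition coefficient = 1.90, kL = 3.10 × 10⁻⁴ min⁻¹)
    starting material + reagent in the reaction phase → target (k = 0.00400 M⁻¹ min⁻¹)
    reagent in the reaction phase + target → over-reacted product (k = 0.00210 M⁻¹ min⁻¹)
    starting material + protic impurity → quenched substrate (k = 1.10 M⁻¹ min⁻¹)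
    reagent in the reaction phase ⇌ dormant form (K = 0.650, k = 1.00 × 10⁻⁴ min⁻¹)

Quenched substrate stands at 2.00%, matching the share, with the protic impurity at 0% of its charge. The remainder of the gap, 5.7 points, is the over-reacted product, at 5.66%. Read at 5.0 d instead, the same flask gives 44.5% target and 59.6% reacted, a gap of 15 points. Taking away the same share leaves 13 points, quenched substrate is still 2.00%, and over-reacted product stands at 13.1%.

(All runs come from a simulation on assumed constants; the scatter is artificial.)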